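Assumption: the target has no stereocentre (it is achiral), so no enantioselective step is needed.

**Retrosynthetic overview**
1. Target 17 ⇐ allyl ether 16 by deallylation (last step, neutral conditions).
2. Key disconnection, C4–C4a of the pyran ring: 16 ⇐ phenol 12 + prenal 13 by intermolecular aldol addition, then dehydration and oxa-6π ring closure. The allyl ether caps the second oxygen next to the reacting carbon, so the pyran can only close onto the oxygen para to the ketone.
3. 12 ⇐ 10 ⇐ 5: the prenyl group is placed between two protected oxygens by O-prenylation and para-Claisen/Cope rearrangement, followed by MOM/allyl exchange.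
4. Benzophenone 4 ⇐ phloroglucinol 1 + 3-hydroxybenzonitrile 2 (Houben–Hoesch acylation).
5. Ring order: both benzene rings are bought; the pyran ring is the only ring made (step 7).

**Route**

Step 1
Reactants: 1 phloroglucinol; 2 3-hydroxybenzonitrile
Product: 4 (3-hydroxyphenyl)(2,4,6-trihydroxyphenyl)methanone, via ketiminium chloride 3 (not isolated)
Conditions: HCl (g), ZnCl2 (0.3 equiv), Et2O, 0 °C to rt; then H2O, reflux
Reagents that add atoms: water, O
Why: Houben–Hoesch acylation, in which the nitrilium ion from 2 attacks the symmetric, very electron-rich phloroglucinol once (the precipitated ketiminium salt is deactivated) and hydrolysis gives the ketone; no stereocentre is formed.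

Step 2
Reactants: 4 (3-hydroxyphenyl)(2,4,6-trihydroxyphenyl)methanone
Product: 5 [2-hydroxy-4,6-bis(methoxymethoxy)phenyl][3-(methoxymethoxy)phenyl]methanone
Conditions: MOMCl (3.1 equiv), i-Pr2NEt, CH2Cl2, 0 °C to rt
Reagents that add atoms: chloromethyl methyl ether, COCCl
Why: Williamson-type O-alkylation (MOM protection) takes the three accessible hydroxyls and stops before the last one, which is hydrogen-bonded to the ketone, as is general for 2,4,6-trihydroxyaryl ketones.

Step 3
Reactants: 5 [2-hydroxy-4,6-bis(methoxymethoxy)phenyl][3-(methoxymethoxy)phenyl]methanone; 6 prenyl bromide (1-bromo-3-methylbut-2-ene)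
Product: 7 [2,4-bis(methoxymethoxy)-6-(3-methylbut-2-enyloxy)phenyl][3-(methoxymethoxy)phenyl]methanone
Conditions: K2CO3, DMF, rt to 50 °C
Reagents that add atoms: none
Why: Williamson ether synthesis on the single remaining phenol, whose phenoxide is alkylated on oxygen by the primary allylic bromide in a polar aprotic solvent.

Step 4
Reactants: 7 [2,4-bis(methoxymethoxy)-6-(3-methylbut-2-enyloxy)phenyl][3-(methoxymethoxy)phenyl]methanone
Product: 10 [6-hydroxy-2,4-bis(methoxymethoxy)-3-(3-methylbut-2-enyl)phenyl][3-(methoxymethoxy)phenyl]methanone, via ortho-dienone 8 (not isolated), via para-dienone 9 (not isolated)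
Conditions: PhNEt2, 200 °C, sealed tube, Ar
Reagents that add atoms: none
Why: Aromatic para-Claisen rearrangement (Claisen then Cope), in which the first [3,3] shift gives an ortho-dienone whose hindered 1,1-dimethylallyl group moves on by a second [3,3] shift to the para carbon between the two MOM ethers, and enolisation returns the chelated phenol with a normal prenyl group, as is known for the analogous acetophenone.

Step 5
Reactants: 10 [6-hydroxy-2,4-bis(methoxymethoxy)-3-(3-methylbut-2-enyl)phenyl][3-(methoxymethoxy)phenyl]methanone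
Product: 11 [6-allyloxy-2,4-bis(methoxymethoxy)-3-(3-methylbut-2-enyl)phenyl][3-(methoxymethoxy)phenyl]methanone
Conditions: allyl bromide, K2CO3, DMF, 50 °C
Reagents that add atoms: allyl bromide, C=CCBr
Why: Williamson O-allylation caps the one oxygen that must not take part in the later pyran closure, with a group that is stable to acid and orthogonal to the MOM ethers.

Step 6
Reactants: 11 [6-allyloxy-2,4-bis(methoxymethoxy)-3-(3-methylbut-2-enyl)phenyl][3-(methoxymethoxy)phenyl]methanone
Product: 12 [6-allyloxy-2,4-dihydroxy-3-(3-methylbut-2-enyl)phenyl](3-hydroxyphenyl)methanone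
Conditions: HCl (3 M in MeOH), rt, short reaction time
Reagents that add atoms: none
Why: Acid-catalysed transacetalisation to methanol cleaves all three MOM ethers while the allyl aryl ether is inert, and brief treatment at room temperature is known to leave a prenyl group flanked by two MOM-protected oxygens uncyclised.

Step 7
Reactants: 12 [6-allyloxy-2,4-dihydroxy-3-(3-methylbut-2-enyl)phenyl](3-hydroxyphenyl)methanone; 13 prenal (3-methylbut-2-enal)
Product: 16 [5-allyloxy-7-hydroxy-2,2-dimethyl-8-(3-methylbut-2-enyl)-2H-chromen-6-yl](3-hydroxyphenyl)methanone, via aldol adduct 14 (not isolated), via ortho-quinone methide 15 (not isolated)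
Conditions: 13 (1.5 equiv), ethylenediammonium diacetate (EDDA, 20 mol%), toluene, 110 °C
Reagents that add atoms: none
Why: Intermolecular aldol addition of the phenol (reacting as its enol) to prenal at the only free carbon of ring A, then dehydration to the ortho-quinone methide and oxa-6π electrocyclisation; the only free hydroxyl next to the new bond is the one para to the ketone (the other neighbour is the allyl ether), so the pyran closes with the required regiochemistry, and the transient carbinol stereocentre is lost.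

Step 8
Reactants: 16 [5-allyloxy-7-hydroxy-2,2-dimethyl-8-(3-methylbut-2-enyl)-2H-chromen-6-yl](3-hydroxyphenyl)methanone
Product: 17 [5,7-dihydroxy-2,2-dimethyl-8-(3-methylbut-2-enyl)-2H-chromen-6-yl](3-hydroxyphenyl)methanone
Conditions: Pd(PPh3)4 (5 mol%), morpholine (10 equiv), THF, rt, Ar
Reagents that add atoms: none
Why: Tsuji–Trost-type deallylation, in which zerovalent palladium ionises the aryl allyl ether to a pi-allyl complex that excess morpholine captures, leaving the chromene, prenyl group and ketone untouched.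

**Compound list**
1 | phloroglucinol (benzene-1,3,5-triol) | Oc1cc(O)cc(O)c1 | starting material
2 | 3-hydroxybenzonitrile | N#Cc1cccc(O)c1 | starting material
3 | (3-hydroxyphenyl)(2,4,6-trihydroxyphenyl)methaniminium chloride | [NH2+]=C(c1cccc(O)c1)c1c(O)cc(O)cc1O.[Cl-] | intermediate
4 | (3-hydroxyphenyl)(2,4,6-trihydroxyphenyl)methanone | O=C(c1cccc(O)c1)c1c(O)cc(O)cc1O | intermediate
5 | [2-hydroxy-4,6-bis(methoxymethoxy)phenyl][3-(methoxymethoxy)phenyl]methanone | COCOc1cccc(c1)C(=O)c1c(O)cc(OCOC)cc1OCOC | intermediate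
6 | prenyl bromide (1-bromo-3-methylbut-2-ene) | CC(C)=CCBr | starting material
7 | [2,4-bis(methoxymethoxy)-6-(3-methylbut-2-enyloxy)phenyl][3-(methoxymethoxy)phenyl]methanone | COCOc1cccc(c1)C(=O)c1c(OCC=C(C)C)cc(OCOC)cc1OCOC | intermediate
8 | 2-[3-(methoxymethoxy)benzoyl]-3,5-bis(methoxymethoxy)-6-(2-methylbut-3-en-2-yl)cyclohexa-2,4-dien-1-one (ortho-dienone) | O=C1C(C(=O)c2cccc(OCOC)c2)=C(OCOC)C=C(OCOC)C1C(C)(C)C=C | intermediate
9 | 2-[3-(methoxymethoxy)benzoyl]-3,5-bis(methoxymethoxy)-4-(3-methylbut-2-enyl)cyclohexa-2,5-dien-1-one (para-dienone) | O=C1C=C(OCOC)C(CC=C(C)C)C(OCOC)=C1C(=O)c1cccc(OCOC)c1 | intermediate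
10 | [6-hydroxy-2,4-bis(methoxymethoxy)-3-(3-methylbut-2-enyl)phenyl][3-(methoxymethoxy)phenyl]methanone | COCOc1cccc(c1)C(=O)c1c(O)cc(OCOC)c(CC=C(C)C)c1OCOC | intermediate
11 | [6-allyloxy-2,4-bis(methoxymethoxy)-3-(3-methylbut-2-enyl)phenyl][3-(methoxymethoxy)phenyl]methanone | COCOc1cccc(c1)C(=O)c1c(OCC=C)cc(OCOC)c(CC=C(C)C)c1OCOC | intermediate
12 | [6-allyloxy-2,4-dihydroxy-3-(3-methylbut-2-enyl)phenyl](3-hydroxyphenyl)methanone | O=C(c1cccc(O)c1)c1c(OCC=C)cc(O)c(CC=C(C)C)c1O | intermediate
13 | prenal (3-methylbut-2-enal) | CC(C)=CC=O | starting material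
14 | [2-allyloxy-4,6-dihydroxy-3-(1-hydroxy-3-methylbut-2-enyl)-5-(3-methylbut-2-enyl)phenyl](3-hydroxyphenyl)methanone (aldol adduct, racemic carbinol) | O=C(c1cccc(O)c1)c1c(OCC=C)c(C(O)C=C(C)C)c(O)c(CC=C(C)C)c1O | intermediate
15 | 5-allyloxy-3-hydroxy-4-(3-hydroxybenzoyl)-6-(3-methylbut-2-enylidene)-2-(3-methylbut-2-enyl)cyclohexa-2,4-dien-1-one (ortho-quinone methide) | O=C1C(CC=C(C)C)=C(O)C(C(=O)c2cccc(O)c2)=C(OCC=C)C1=CC=C(C)C | intermediate
16 | [5-allyloxy-7-hydroxy-2,2-dimethyl-8-(3-methylbut-2-enyl)-2H-chromen-6-yl](3-hydroxyphenyl)methanone | O=C(c1cccc(O)c1)c1c(OCC=C)c2C=CC(C)(C)Oc2c(CC=C(C)C)c1O | intermediate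
17 | [5,7-dihydroxy-2,2-dimethyl-8-(3-methylbut-2-enyl)-2H-chromen-6-yl](3-hydroxyphenyl)methanone | CC(C)=CCc1c(O)c(C(=O)c2cccc(O)c2)c(O)c2c1OC(C)(C)C=C2 | target

**Totals**
Total step count: 8. Longest linear sequence: 8 steps (from 1 and 2 to 17).

**Steps most likely to fail, with fallbacks**

Step 4 (thermal para-Claisen/Cope): the relay may stop at the ortho 1,1-dimethylallyl phenol or lose the prenyl group. The fallback sets out from 5 and comes back at 12. It drops the sigmatropic transfer and brings the prenyl group in by direct C-alkylation after deprotection. Compound 5 is allylated (allyl bromide, K2CO3, DMF) to [2-allyloxy-4,6-bis(methoxymethoxy)phenyl][3-(methoxymethoxy)phenyl]methanone F1. The MOM ethers are cleaved (HCl, MeOH, rt) to (2-allyloxy-4,6-dihydroxyphenyl)(3-hydroxyphenyl)methanone F2. F2 is then C-prenylated with 6 and DBU (1 equiv) in THF at 0 °C. The carbon between the two ring-A hydroxyls is the most nucleophilic site and gives 12; one equivalent of base keeps alkylation on ring A because its para-hydroxyl is far more acidic than the ring-B phenol. This detour also moves the acid step to a stage that carries no prenyl group.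

Step 6 (acidic MOM removal next to a prenyl group): the prenyl group may cyclise onto a freed neighbouring phenol to give a chroman. The fallback sets out from 4 and comes back at 12. It carries fluoride-labile silyl ethers instead of acetals, so no acid ever meets the prenyl group. Compound 4 is silylated (TBSCl 3.1 equiv, imidazole, DMF) to [2,4-bis(tert-butyldimethylsilyloxy)-6-hydroxyphenyl][3-(tert-butyldimethylsilyloxy)phenyl]methanone F3. The chelated phenol is etherified under Mitsunobu conditions (3-methylbut-2-en-1-ol, PPh3, DIAD, THF; carbonate bases would strip aryl silyl ethers) to [2,4-bis(tert-butyldimethylsilyloxy)-6-(3-methylbut-2-enyloxy)phenyl][3-(tert-butyldimethylsilyloxy)phenyl]methanone F4. Heating in PhNEt2 at 200 °C rearranges it to [2,4-bis(tert-butyldimethylsilyloxy)-6-hydroxy-3-(3-methylbut-2-enyl)phenyl][3-(tert-butyldimethylsilyloxy)phenyl]methanone F5. A second Mitsunobu reaction (allyl alcohol) gives [6-allyloxy-2,4-bis(tert-butyldimethylsilyloxy)-3-(3-methylbut-2-enyl)phenyl][3-(tert-butyldimethylsilyloxy)phenyl]methanone F6. Buffered TBAF (AcOH, THF, 0 °C) removes the three silyl groups and gives 12.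

Step 7 (aldol/electrocyclisation annulation): the hindered, ketone-bearing ring may condense sluggishly or the quinone methide may oligomerise. The fallback sets out from 12 and comes back at 16. It builds the pyran from the oxygen side instead of by C–C condensation with the aldehyde. The non-chelated ring-A hydroxyl para to the ketone (the most acidic OH) is alkylated with 3-chloro-3-methylbut-1-yne (CuCl2 cat., DBU 1.1 equiv, MeCN, 0 °C) to [6-allyloxy-2-hydroxy-4-(2-methylbut-3-yn-2-yloxy)-3-(3-methylbut-2-enyl)phenyl](3-hydroxyphenyl)methanone F7. Heating F7 in xylene at 135 °C triggers propargyl Claisen rearrangement to the only free ortho carbon, then 1,5-hydrogen shift and oxa-6π closure, which gives 16. At this temperature the allyl aryl ether does not rearrange.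

Further compounds
F1 | step 4 | [2-allyloxy-4,6-bis(methoxymethoxy)phenyl][3-(methoxymethoxy)phenyl]methanone | COCOc1cccc(c1)C(=O)c1c(OCC=C)cc(OCOC)cc1OCOC
F2 | step 4 | (2-allyloxy-4,6-dihydroxyphenyl)(3-hydroxyphenyl)methanone | O=C(c1cccc(O)c1)c1c(OCC=C)cc(O)cc1O
F3 | step 6 | [2,4-bis(tert-butyldimethylsilyloxy)-6-hydroxyphenyl][3-(tert-butyldimethylsilyloxy)phenyl]methanone | CC(C)(C)[Si](C)(C)Oc1cccc(c1)C(=O)c1c(O)cc(O[Si](C)(C)C(C)(C)C)cc1O[Si](C)(C)C(C)(C)C
F4 | step 6 | [2,4-bis(tert-butyldimethylsilyloxy)-6-(3-methylbut-2-enyloxy)phenyl][3-(tert-butyldimethylsilyloxy)phenyl]methanone | CC(C)(C)[Si](C)(C)Oc1cccc(c1)C(=O)c1c(OCC=C(C)C)cc(O[Si](C)(C)C(C)(C)C)cc1O[Si](C)(C)C(C)(C)C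
F5 | step 6 | [2,4-bis(tert-butyldimethylsilyloxy)-6-hydroxy-3-(3-methylbut-2-enyl)phenyl][3-(tert-butyldimethylsilyloxy)phenyl]methanone | CC(C)(C)[Si](C)(C)Oc1cccc(c1)C(=O)c1c(O)cc(O[Si](C)(C)C(C)(C)C)c(CC=C(C)C)c1O[Si](C)(C)C(C)(C)C
F6 | step 6 | [6-allyloxy-2,4-bis(tert-butyldimethylsilyloxy)-3-(3-methylbut-2-enyl)phenyl][3-(tert-butyldimethylsilyloxy)phenyl]methanone | CC(C)(C)[Si](C)(C)Oc1cccc(c1)C(=O)c1c(OCC=C)cc(O[Si](C)(C)C(C)(C)C)c(CC=C(C)C)c1O[Si](C)(C)C(C)(C)C
F7 | step 7 | [6-allyloxy-2-hydroxy-4-(2-methylbut-3-yn-2-yloxy)-3-(3-methylbut-2-enyl)phenyl](3-hydroxyphenyl)methanone | O=C(c1cccc(O)c1)c1c(OCC=C)cc(OC(C)(C)C#C)c(CC=C(C)C)c1O
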